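**Retrosynthetic overview**

1. Target 18 ⇐ bis-tert-butyl ester 17 (TFA) ⇐ crossed Kolbe electrolysis of butenolide acid 13 with adipic acid mono-tert-butyl ester 14, which forms the side-chain C10′–C11′ bond with loss of two CO2.
2. Enabling feature: the bond lies inside the unbranched (CH2)14 tether between ring C5 and the terminal CO2H. Both flanking carbons are plain CH2 groups with no heteroatom, branch or π system nearby, so the two ω-acids give primary radicals that couple and are not oxidised further. The ring O1–C2(=O)–C3(Me)=C4(CO2tBu)–C5 is ten carbons away and its alkene is tetrasubstituted and electron-poor.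
3. 13 ⇐ RuO4 cleavage of the terminal alkene of 11; the ring CO2tBu ⇐ Pd-catalysed hydroxycarbonylation of tetronate triflate 8, then tert-butylation.
4. The only ring, the butenolide, is formed once, by Dieckmann closure of the C3–C4 bond in the O-propionyl α-hydroxy ester 6.
5. The C5 stereocentre comes from the chiral pool: methyl (R)-glycidate 2, opened at its CH2 by the Grignard reagent of 11-bromoundec-1-ene 1.

Key step: step 8

Remark: CIP analysis of the given SMILES gives (R) at the ring carbon that bears the chain. The text uses butenolide numbering (O1, C2=O, C3-Me, C4-carboxyl, C5-H, chain C1′ to C15′); the systematic names number the same ring carbon as C2 of a 2,5-dihydrofuran. Compounds 1, 2, 5 and 14 are taken as purchasable.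

**Route**

Step 1
Reactants: 1 11-bromoundec-1-ene; 2 methyl (2R)-oxirane-2-carboxylate
Product: 4 methyl (2R)-2-hydroxytetradec-13-enoate, via undec-10-en-1-ylmagnesium bromide 3 (not isolated)
Conditions: 1 (1.3 equiv), Mg, THF, 45 °C; then CuI (10 mol%), 2, THF, −40 → −20 °C; cold 1 M HCl
Reagents that add atoms: none
Why: Copper(I)-catalysed SN2 opening of the terminal epoxide by a primary Grignard reagent (cuprate epoxide opening) at the unsubstituted CH2 should outrun addition to the methyl ester at −40 °C, and since no bond to C2 is broken the (R) centre of the glycidate becomes the (R) carbinol that ends as ring C5.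

Step 2
Reactants: 4 methyl (2R)-2-hydroxytetradec-13-enoate; 5 propanoyl chloride
Product: 6 methyl (2R)-2-(propanoyloxy)tetradec-13-enoate
Conditions: pyridine, DMAP (cat.), CH2Cl2, 0 °C → rt
Reagents that add atoms: none
Why: DMAP-catalysed O-acylation of a secondary alcohol with an acid chloride; the stereocentre is not involved.

Step 3
Reactants: 6 methyl (2R)-2-(propanoyloxy)tetradec-13-enoate
Product: 7 (5R)-5-(dodec-11-en-1-yl)-4-hydroxy-3-methylfuran-2(5H)-one
Conditions: LiHMDS (2.3 equiv), THF, −78 → −20 °C; 1 M HCl
Reagents that add atoms: none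
Why: Dieckmann (intramolecular Claisen) condensation of an α-acyloxy ester: the propionate enolate attacks the methyl ester to close the five-membered ring (5-exo-trig), and the second equivalent of base converts the product into its tetronate anion, which drives the reaction and protects C5–H from deprotonation, so the configuration should be kept.

Step 4
Reactants: 7 (5R)-5-(dodec-11-en-1-yl)-4-hydroxy-3-methylfuran-2(5H)-one
Product: 8 (2R)-2-(dodec-11-en-1-yl)-4-methyl-5-oxo-2,5-dihydrofuran-3-yl trifluoromethanesulfonate
Conditions: Tf2O (1.1 equiv), iPr2NEt (1.2 equiv), CH2Cl2, −78 °C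
Reagents that add atoms: trifluoromethanesulfonic anhydride O=S(=O)(OS(=O)(=O)C(F)(F)F)C(F)(F)F
Why: O-sulfonylation (enol triflate formation) of the acidic vinylogous-acid OH at C4 with a hindered amine at low temperature should leave C5 untouched.

Step 5
Reactants: 8 (2R)-2-(dodec-11-en-1-yl)-4-methyl-5-oxo-2,5-dihydrofuran-3-yl trifluoromethanesulfonate
Product: 10 (2R)-2-(dodec-11-en-1-yl)-4-methyl-5-oxo-2,5-dihydrofuran-3-carboxylic acid, via mixed acetic carboxylic anhydride 9 (not isolated)
Conditions: Pd(OAc)2 (5 mol%), dppf (10 mol%), KOAc (4 equiv), CO (1 atm), DMSO, 60 °C; then H2O, dilute HCl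
Reagents that add atoms: carbon monoxide [C-]#[O+]; potassium acetate CC(=O)[O-].[K+]; water O
Why: Palladium-catalysed hydroxycarbonylation of a vinyl triflate: oxidative addition into the electron-poor C4–OTf bond, CO insertion and capture of the acyl-palladium by acetate give the mixed anhydride 9, which water cleaves on work-up; the isolated terminal alkene is a far poorer partner for the acyl-palladium than CO and acetate.

Step 6
Reactants: 10 (2R)-2-(dodec-11-en-1-yl)-4-methyl-5-oxo-2,5-dihydrofuran-3-carboxylic acid
Product: 11 tert-butyl (2R)-2-(dodec-11-en-1-yl)-4-methyl-5-oxo-2,5-dihydrofuran-3-carboxylate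
Conditions: tert-butyl 2,2,2-trichloroacetimidate (2.5 equiv), BF3·OEt2 (cat.), CH2Cl2/cyclohexane, rt
Reagents that add atoms: tert-butyl 2,2,2-trichloroacetimidate CC(C)(C)OC(=N)C(Cl)(Cl)Cl
Why: Acid-catalysed tert-butylation of a carboxylic acid with the trichloroacetimidate runs without base, so the C5–H γ to the lactone carbonyl should not epimerise and the terminal alkene is untouched.

Step 7
Reactants: 11 tert-butyl (2R)-2-(dodec-11-en-1-yl)-4-methyl-5-oxo-2,5-dihydrofuran-3-carboxylate
Product: 13 11-[(2R)-3-(tert-butoxycarbonyl)-4-methyl-5-oxo-2,5-dihydrofuran-2-yl]undecanoic acid, via 11-oxoundecyl aldehyde 12 (not isolated)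
Conditions: RuCl3·xH2O (3 mol%), NaIO4 (4.2 equiv), CCl4/MeCN/H2O, rt
Reagents that add atoms: sodium periodate [Na+].[O-]I(=O)(=O)=O; water O
Why: Catalytic RuO4 (RuCl3/NaIO4 oxidative alkene cleavage) should attack the electron-rich monosubstituted alkene and oxidise the aldehyde 12 in situ, whereas the tetrasubstituted ring alkene flanked by two carbonyl groups is strongly deactivated towards this electrophilic oxidant.

Step 8
Reactants: 13 11-[(2R)-3-(tert-butoxycarbonyl)-4-methyl-5-oxo-2,5-dihydrofuran-2-yl]undecanoic acid; 14 6-(tert-butoxy)-6-oxohexanoic acid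
Product: 17 tert-butyl (2R)-2-[15-(tert-butoxy)-15-oxopentadecyl]-4-methyl-5-oxo-2,5-dihydrofuran-3-carboxylate, via butenolide decyl radical 15 (not isolated), via 5-tert-butoxy-5-oxopentyl radical 16 (not isolated)
Conditions: 14 (6 equiv), KOH (5 mol% of total acid), MeOH, undivided cell, Pt anode/Pt cathode, constant current ca. 0.2 A cm⁻², 20–25 °C, stopped before the electrolyte reaches neutrality
Reagents that add atoms: none
Why: Crossed Kolbe electrolysis: at the platinum anode both carboxylates are oxidised at high current density, the acyloxy radicals lose CO2, and the primary alkyl radicals 15 and 16 combine at the electrode surface to form the C10′–C11′ bond while protons are reduced to H2 at the cathode. The closest known reaction type is the mixed Kolbe coupling of a fatty acid with a dicarboxylic acid half-ester, the classical electrochemical chain extension. No ring is closed and no stereocentre is formed; the only stereocentre, C5, lies ten methylene groups from the radical centre, and the electrolyte stays weakly acidic because free acid is in excess and the electrolysis is stopped early, so its γ-proton should not be removed. The step needs cross-coupling over homo-coupling, which is secured statistically by the six-fold excess of the cheap half-ester 14; its symmetrical dimer, di-tert-butyl decanedioate, should be separable by chromatography. It also needs radical rather than cation (Hofer–Moest) behaviour, which the unbranched CH2 radicals without α-heteroatom, the smooth Pt anode and methanol favour. The tetrasubstituted, doubly acceptor-flanked C3=C4 bond is too hindered to trap alkyl radicals, and the tert-butyl esters and the lactone are inert at the anode.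

Step 9
Reactants: 17 tert-butyl (2R)-2-[15-(tert-butoxy)-15-oxopentadecyl]-4-methyl-5-oxo-2,5-dihydrofuran-3-carboxylate
Product: 18 (2R)-2-(14-carboxytetradecyl)-4-methyl-5-oxo-2,5-dihydrofuran-3-carboxylic acid
Conditions: TFA/CH2Cl2 (1:2), 0 °C → rt
Reagents that add atoms: none
Why: Acidolysis of both tert-butyl esters by TFA (AAL1 cleavage, the tert-butyl cation leaving as isobutene) should leave the lactone, the ring alkene and the C5 stereocentre untouched because no base or nucleophile is present.

**Compound list**

1 | 11-bromoundec-1-ene | C=CCCCCCCCCCBr | starting material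
2 | methyl (2R)-oxirane-2-carboxylate | COC(=O)[C@H]1CO1 | starting material
3 | undec-10-en-1-ylmagnesium bromide | C=CCCCCCCCCC[Mg]Br | intermediate
4 | methyl (2R)-2-hydroxytetradec-13-enoate | COC(=O)[C@H](O)CCCCCCCCCCC=C | intermediate
5 | propanoyl chloride | CCC(=O)Cl | starting material
6 | methyl (2R)-2-(propanoyloxy)tetradec-13-enoate | COC(=O)[C@H](OC(=O)CC)CCCCCCCCCCC=C | intermediate
7 | (5R)-5-(dodec-11-en-1-yl)-4-hydroxy-3-methylfuran-2(5H)-one | CC1=C(O)[C@@H](CCCCCCCCCCC=C)OC1=O | intermediate
8 | (2R)-2-(dodec-11-en-1-yl)-4-methyl-5-oxo-2,5-dihydrofuran-3-yl trifluoromethanesulfonate | CC1=C(OS(=O)(=O)C(F)(F)F)[C@@H](CCCCCCCCCCC=C)OC1=O | intermediate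
9 | acetic (2R)-2-(dodec-11-en-1-yl)-4-methyl-5-oxo-2,5-dihydrofuran-3-carboxylic anhydride | CC1=C(C(=O)OC(C)=O)[C@@H](CCCCCCCCCCC=C)OC1=O | intermediate
10 | (2R)-2-(dodec-11-en-1-yl)-4-methyl-5-oxo-2,5-dihydrofuran-3-carboxylic acid | CC1=C(C(=O)O)[C@@H](CCCCCCCCCCC=C)OC1=O | intermediate
11 | tert-butyl (2R)-2-(dodec-11-en-1-yl)-4-methyl-5-oxo-2,5-dihydrofuran-3-carboxylate | CC1=C(C(=O)OC(C)(C)C)[C@@H](CCCCCCCCCCC=C)OC1=O | intermediate
12 | tert-butyl (2R)-4-methyl-5-oxo-2-(11-oxoundecyl)-2,5-dihydrofuran-3-carboxylate | CC1=C(C(=O)OC(C)(C)C)[C@@H](CCCCCCCCCCC=O)OC1=O | intermediate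
13 | 11-[(2R)-3-(tert-butoxycarbonyl)-4-methyl-5-oxo-2,5-dihydrofuran-2-yl]undecanoic acid | CC1=C(C(=O)OC(C)(C)C)[C@@H](CCCCCCCCCCC(=O)O)OC1=O | intermediate
14 | 6-(tert-butoxy)-6-oxohexanoic acid (adipic acid mono-tert-butyl ester) | OC(=O)CCCCC(=O)OC(C)(C)C | starting material
15 | 10-[(2R)-3-(tert-butoxycarbonyl)-4-methyl-5-oxo-2,5-dihydrofuran-2-yl]decyl radical | CC1=C(C(=O)OC(C)(C)C)[C@@H](CCCCCCCCC[CH2])OC1=O | intermediate
16 | 5-(tert-butoxy)-5-oxopentyl radical | [CH2]CCCC(=O)OC(C)(C)C | intermediate
17 | tert-butyl (2R)-2-[15-(tert-butoxy)-15-oxopentadecyl]-4-methyl-5-oxo-2,5-dihydrofuran-3-carboxylate | CC1=C(C(=O)OC(C)(C)C)[C@@H](CCCCCCCCCCCCCCC(=O)OC(C)(C)C)OC1=O | intermediate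
18 | (2R)-2-(14-carboxytetradecyl)-4-methyl-5-oxo-2,5-dihydrofuran-3-carboxylic acid | CC1=C(C(=O)O)[C@@H](CCCCCCCCCCCCCCC(=O)O)OC1=O | target

**Step count**

Total steps: 9. Longest linear sequence: 9 steps (1 or 2 → 18); compound 14 enters at step 8.

**Steps most likely to fail**

Step 8 (Kolbe coupling). Homo-coupling and disproportionation of the radicals may consume the valuable acid, and base building up near the cathode may epimerise C5. Fallback: setting out from 13, esterification with N-hydroxyphthalimide (N,N′-diisopropylcarbodiimide, DMAP cat., CH2Cl2) should give the redox-active N-(acyloxy)phthalimide ester F1. Tert-butyl 5-bromopentanoate is converted by zinc insertion (Zn dust, LiCl, THF, 50 °C) into [5-(tert-butoxy)-5-oxopentyl]zinc bromide F2. Nickel-catalysed decarboxylative alkyl–alkyl cross-coupling of F1 with F2 (NiCl2·glyme, 4,4′-di-tert-butyl-2,2′-bipyridine, THF/DMF, rt) forms the same C10′–C11′ bond and returns to the route at 17.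

Step 3 (Dieckmann closure). Competing deprotonation at the carbinol carbon of the α-acyloxy ester may erode the configuration, and intermolecular Claisen or acyl transfer may lower conversion. Fallback: setting out from 4, silylation (TBSCl, imidazole, DMF) gives methyl (2R)-2-[(tert-butyldimethylsilyl)oxy]tetradec-13-enoate F3. Saponification (LiOH, THF/H2O, 0 °C) gives (2R)-2-[(tert-butyldimethylsilyl)oxy]tetradec-13-enoic acid F4. Masamune–Brooks homologation (1,1′-carbonyldiimidazole, THF; then the magnesium salt of ethyl hydrogen methylmalonate, rt) gives the β-keto ester ethyl (4R)-4-[(tert-butyldimethylsilyl)oxy]-2-methyl-3-oxohexadec-15-enoate F5 under near-neutral conditions. HCl in MeOH then removes the silyl group, and the freed hydroxyl lactonises onto the ethyl ester; the fallback returns to the route at 7.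

Step 5 (hydroxycarbonylation). Acetate may attack the vinylogous acyl triflate and return the tetronate before palladium inserts, and prolonged warming with acetate may erode C5. Fallback: setting out from 8, reductive carbonylation without an oxygen nucleophile (Pd(PPh3)4, CO, slow addition of Bu3SnH, THF, 50 °C; formylation of a vinyl triflate) should give (2R)-2-(dodec-11-en-1-yl)-4-methyl-5-oxo-2,5-dihydrofuran-3-carbaldehyde F6. Pinnick oxidation (NaClO2, NaH2PO4, 2-methylbut-2-ene, tBuOH/H2O) then gives the acid, and the fallback returns to the route at 10.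

**Further compounds**

F1 | step 8 | 1,3-dioxoisoindolin-2-yl 11-[(2R)-3-(tert-butoxycarbonyl)-4-methyl-5-oxo-2,5-dihydrofuran-2-yl]undecanoate | CC1=C(C(=O)OC(C)(C)C)[C@@H](CCCCCCCCCCC(=O)ON2C(=O)c3ccccc3C2=O)OC1=O
F2 | step 8 | [5-(tert-butoxy)-5-oxopentyl]zinc bromide | CC(C)(C)OC(=O)CCCC[Zn]Br
F3 | step 3 | methyl (2R)-2-[(tert-butyldimethylsilyl)oxy]tetradec-13-enoate | COC(=O)[C@H](O[Si](C)(C)C(C)(C)C)CCCCCCCCCCC=C
F4 | step 3 | (2R)-2-[(tert-butyldimethylsilyl)oxy]tetradec-13-enoic acid | OC(=O)[C@H](O[Si](C)(C)C(C)(C)C)CCCCCCCCCCC=C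
F5 | step 3 | ethyl (4R)-4-[(tert-butyldimethylsilyl)oxy]-2-methyl-3-oxohexadec-15-enoate (mixture at C2) | CCOC(=O)C(C)C(=O)[C@H](O[Si](C)(C)C(C)(C)C)CCCCCCCCCCC=C
F6 | step 5 | (2R)-2-(dodec-11-en-1-yl)-4-methyl-5-oxo-2,5-dihydrofuran-3-carbaldehyde | CC1=C(C=O)[C@@H](CCCCCCCCCCC=C)OC1=O
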